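The data were generated by integration with constants of no real substance, and the scatter is random.

A racemate starts with no excess, so whatever the left-handed substrate has lost beyond the right-handed substrate must stand as excess of left-handed product, as long as each product keeps its hand.

common to all: free catalyst 0.26 mol%
- red: left-handed substrate 0.020 M; right-handed substrate 0.020 M; reagent 0.80 equiv; the very flask that is asked about, followed so far
- grey: left-handed substrate 0.010 M; right-handed substrate 0.010 M; reagent 0.80 equiv; run made earlier
- flask: left-handed substrate 0.020 M; right-handed substrate 0.020 M; reagent 0.800 equiv; time 20 min

- red (time / min: left-handed substrate / %, right-handed substrate / %): 0.500: 48.0, 48.8; 1.50: 46.2, 47.6; 3.00: 44.1, 46.2; 4.00: 42.3, 45.2; 6.00: 38.8, 44.1; 8.00: 37.8, 42.4; 10.0: 35.6, 40.6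
- grey (time / min: left-handed substrate / %, right-handed substrate / %): 0.833: 48.9, 49.1; 2.00: 48.1, 49.3; 4.00: 46.4, 47.7; 6.00: 45.2, 47.6; 8.00: 43.3, 45.5; 12.0: 41.7, 44.4; 15.0: 39.4, 43.8

(each reading ± 0.5 percentage points)

- free catalyst is single-handed; left-handed substrate and right-handed substrate are mirror images of each other, charged as a racemate, each of them at the stated concentration
- what was read earlier has a scatter of 0.5 percentage points, one standard deviation
- an excess is the difference of the two amounts in percent of their sum
- an excess is below zero if the other one leads

* part of the left-handed substrate and right-handed substrate charged together that has reacted at 20 min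
* excess of left-handed product over right-handed product in the product at 20 min
* excess of right-handed substrate over left-handed substrate among what is left of the two at 20 min

That excess hangs on two things, read in the red run at 10.0 min: the lead of the right-handed substrate over the left-handed, and the loss of the pair. One scatter on the lead moves the answer by 2.1 percentage points, and one scatter on the loss moves it by 0.44 points, so I must know the lead well and need not worry about the loss.

The loss reads 23.8% and the lead 5 points. Their ratio, 21.0%, is my mirror excess m, the lead divided by the loss. The grey run at 15.0 min reads 26.2%. No reading shows a product, so m is what I expect for eP only if each product keeps its hand.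

The forecast gives c = 35%, eS = 10.7% and eP = 20%, on the ground that “selectivity is about 1.7 and stays roughly constant”. From its own c and eS, m is 19.9%, the same as its eP.

The flask gives c = 32.2%, eS = 8.72% and eP = 0.895%, by this scheme:

    free catalyst + left-handed substrate ⇌ catalyst intermediate A (K = 130 L mol⁻¹, k = 3100 L mol⁻¹ s⁻¹)
    free catalyst + right-handed substrate ⇌ catalyst intermediate B (K = 220 L mol⁻¹, k = 190 L mol⁻¹ s⁻¹)
    reagent + catalyst intermediate A → free catalyst + left-handed product (k = 54.0 L mol⁻¹ s⁻¹)
    reagent + catalyst intermediate B → free catalyst + right-handed product (k = 25.0 L mol⁻¹ s⁻¹)
    left-handed product ⇌ right-handed product (k = 0.00230 s⁻¹)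
    2 free catalyst → spent catalyst A (k = 7.00 L mol⁻¹ s⁻¹)
    free catalyst → spent catalyst B (k = 0.00140 s⁻¹)

From the flask's c and eS, m is 18.4%, and eP stands far below it and far below the reading 21.0%. The half-life of left-handed product by its forward step to right-handed product, the way back not counted, is 5.0 min, short against 20 min, and at that time the left-handed product stands at 16.2% and the right-handed at 15.9%. In the neighbour flask with 0.065 mol% of free catalyst, m from its c and eS is 24.3%, and its eP is 2.99%.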